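This closed, stirred vessel starts with no dissolved reagent, so reagent has to enter from the held gas.

    starting material + target ⇌ idle adduct, settled at all times (K1 = 5.1 /M)
    second substrate + reagent ⇌ second product (K2 = 2.14 /M, k2 = 0.0342 /M/min)
    starting material + reagent ⇌ target (K3 = 14 /M, k3 = 0.443 /M/min)
    gas ⇌ reagent, rate k4*(csat - [reagent]) (k4 = 0.0385 /min, csat = 160 mM)

all flasks: second substrate 0.450 M; gas 160 mM (held); time 20 min

|  | starting material |
|---|---|
| larch | 0.12 M |
| alder | 0.25 M |
| cedar | 0.50 M |
| ash | 1.0 M |

- in percentages every species weighs as the starting material in it: one idle adduct counts as two
- for target the idle adduct is counted in
- at the start none of reagent is dissolved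
- in an amount of target, one idle adduct counts as one target
- the concentration of target that is asked is that of its free form alone
- "hardly changes" means that all values lie within two and a half points (for a concentration: within two and a half percent of the largest)
- run time (larch): 20 min

- [target] (only what is free in solution) at the end for larch, alder, cedar, ash, in this order
- the course of these numbers from the first flask to the last (falls all the way / falls, then rises / hardly changes / rises all the way / rises, then falls)

**The ration.** Write the balance of dissolved reagent: it enters by transfer and leaves by the two reactions. The gas delivers at full rate only while dissolved reagent stands at zero. That full rate kept up for the run, the transfer coefficient times saturation times time, is the ration R, 0.123 M. In alder it is smaller than the starting material charged, and in cedar too. The gas is held, so R bounds what enters in 20 min; it is not a charge.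

**Loss and capture.** Holding the substrates at their charges makes the balance pseudo-first-order, with a rate λ. This sums the target step's constant times starting material, the second-product step's constant times second substrate, and the transfer coefficient. The target step's term over λ is the capture share φ. The reciprocal of λ is a lag, and the run loses that part of its time. So the target formed, idle adduct counted, is R times φ times the unlagged part of the run. The free share f of that target is the reciprocal of one plus the adduct constant times the charge.

**Two neighbours.** Alder has λ = 0.165 /min, and cedar has 0.275 /min. My reckoning gives alder 0.0577 M of target and cedar more, 0.0811 M. But f drops from 0.440 to 0.282. Free target is therefore 0.0254 M in alder and a little less, 0.0228 M, in cedar.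

**The forecast.** It gives 0.019 M, 0.023 M, 0.024 M, 0.018 M, and the shape rises, then falls, holding that “the excess starting material ties most of the target up as idle adduct”. It puts cedar above alder, the reverse of my order.

**The flasks.** They give 0.0190 M, 0.0251 M, 0.0248 M, 0.0181 M, and the shape rises, then falls, so the forecast stands within its margin. The row turns at 0.35 M; its shape would fail with that turn outside the charges 0.12 M to 1.0 M. In alder, the reagent in target (idle adduct counted in), second product and solution comes to 81.8% of R. In ash, where λ is 0.497 /min, R yields 0.0162 M of free target, and the flask reads 0.0181 M.

Its constants belong to no real substance.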